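## Structural features

The target 28 is a trans-2-aryl-3-(hydroxymethyl)-2,3-dihydro-1-benzofuran. Ring A (benzene) is fused through C3a and C7a to the five-membered ring O1–C2–C3, and carries a methoxy group at C7 and a 3-(sulfooxy)propyl chain at C5. C2 carries a 4-hydroxy-3-methoxyphenyl ring (ring B) and C3 a hydroxymethyl group; the two stereocentres are adjacent, (2S,3R), with the aryl and CH2OH groups trans. Three groups are fragile: the primary alkyl hydrogen sulfate (lost in acid, and it makes every later intermediate polar), the C2–O1 bond (a 4-hydroxybenzylic aryl ether that ionises in acid and is sensitive to hydrogenolysis) and the free phenol (easily oxidised). Three hydroxyls (the phenol, the hindered primary one at C3 and the unhindered primary one on the chain) must be told apart so that only the chain oxygen is sulfated. The real difficulty is the absolute configuration at C3 together with the trans relation to C2, while a handle for the chain is kept at C5. The key step uses the fact that C2 is the benzylic carbon para to the phenolic hydroxyl of ring B, so it can become the exocyclic carbon of a para-quinone methide; O1, the phenolic oxygen of ring A, then closes a five-membered ring onto that carbon, and C3, already in place, decides the face.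

## Logic of the disconnections

**28 from 26 (through 27).** The two acyl–oxygen bonds of the acetates (ring B phenol and C3 hydroxymethyl) and the sodium–sulfate ion pair are cut last. A sulfate monoester tolerates methoxide but not acid, so everything else is unmasked in one basic operation after it is in place. The forward step must not open the 4-hydroxybenzylic ether, and the final acidification must be brief and cold.

**26 from 25.** The O–S bond is cut. Monosulfation is only secure if a single hydroxyl is free, so 25 has the chain alcohol free and the other two hydroxyls as acetates. This removes a three-way selectivity problem.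

**25 from 24, and 24 from 20 and 22 (through 23).** The silyl ether is cut, then the C5–C(sp3) bond. The chain becomes a three-carbon unit from 21, and bromine stays at C5, where the ring-forming step needs it anyway. The coupling must engage an electron-rich aryl bromide without hydrolysing an aryl acetate, and the silyl ether must come off without touching the acetates.

**20 from 19.** The acyl–oxygen bond at the ring B phenol is cut. That phenol must be free for ring closure and masked before sulfation; a second acetate keeps the end game to one deprotection.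

**19 from 17 (through 18).** The O1–C2 bond is cut. This removes the heterocycle and the C2 stereocentre together and leaves an acyclic 2,3-diarylpropyl acetate with one stereocentre. That centre has the same spatial arrangement as C3 of 28; it is labelled (2R) in 17 and (3R) in 19, and C2 is (S). The forward step must oxidise ring B and not ring A, let C3 set C2, and leave the C3–H bond alone. The design answers are the bromine at C5, the acetate (no free alcohol to compete as nucleophile), both phenols free, and a limiting amount of oxidant. The bromine excludes only the para mode on ring A; an ortho-quinone methide through C3–H remains conceivable and is treated as a risk.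

**17 from 16, and 16 from 15.** The two O–allyl bonds and the acetyl–oxygen bond are cut. Allyl ethers are used for both phenols because they leave together under neutral conditions that spare C–Br and the acetate, which hydrogenolysis of benzyl ethers would not. The acetate goes on before the phenols are freed, so the aliphatic hydroxyl never competes with them.

**15 from 14, and 14 from 8 and 12 (through 13).** After reductive removal of the auxiliary, the bond between the stereocentre and the ring B benzylic carbon (C2–C3 of the future heterocycle) is cut. The stereocentre then sits α to an imide carbonyl, where the oxazolidinone controls the face of alkylation, and the skeleton divides into one ring A and one ring B building block. The forward step needs the (4R) auxiliary, which should give the (2R) centre, and a cold quench to avoid epimerising the acidic α-aryl position.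

**8 from 5 and 6; 5 from 4, 3, 2 and 1.** The N–acyl bond is cut, and the bond between the benzylic carbon and the carboxyl carbon is traced back to an aldehyde one carbon shorter. 1 already has bromine, hydroxyl and methoxy where C5, O1 and C7 will be, so no aromatic substitution is needed. The cost is a three-step homologation through a sensitive arylacetaldehyde.

**12 from 11, 10 and 9.** The C–Br bond, the alcohol oxidation level and the O–allyl bond are cut in turn, which reaches 9.

## Other disconnections considered

**Alternative 1:** The cut is through C2–C3 and O1–C2: ring A with C3 arrives as an ortho-quinone methide and C2 with ring B as a one-carbon ylide unit. In the forward step Cs2CO3 would expel toluenesulfinate from the racemic sulfone 2-[2-(benzyloxy)-1-(4-methylbenzenesulfonyl)ethyl]-6-methoxy-4-{3-[(triisopropylsilyl)oxy]propyl}phenol A1. The ylide from the C2-symmetric sulfonium salt trans-1-{[4-(benzyloxy)-3-methoxyphenyl]methyl}-2,5-dimethylthiolan-1-ium trifluoromethanesulfonate A2 (the enantiomer that gives the (2S,3R) ring) would add to the methide carbon. The phenoxide would then displace the sulfide at the ylide carbon in a 5-exo-tet closure to give (2S,3R)-3-[(benzyloxy)methyl]-2-[4-(benzyloxy)-3-methoxyphenyl]-7-methoxy-5-{3-[(triisopropylsilyl)oxy]propyl}-2,3-dihydro-1-benzofuran A3.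
- In favour: both ring bonds and both stereocentres form in one convergent operation, the chain is present from the start, no bromine or cross-coupling is needed, and the anti betaine normally closes to the trans ring.
- Against: the ortho-quinone methide from A1 carries an alkyl group with an α-hydrogen and a β-benzyloxy group, so tautomerisation to a vinylphenol and β-elimination compete. Such annulations are best established for aryl-substituted ortho-quinone methides. The absolute configuration rests on a stoichiometric chiral sulfide acting on a semi-stabilised ylide, and any shortfall gives enantiomers, not separable diastereomers. The end game needs hydrogenolysis of two benzyl ethers beside the sulfate and the hydrogenolysis-prone C2–O1 bond.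
- Comparison: on step economy and convergence Alternative 1 is clearly the better (about ten steps against nineteen). On the trans relation the two are equal, since both rely on the more stable arrangement. On mechanism and absolute control the chosen plan is safer: each bond has close precedent on its substrate class, and the auxiliary step gives a minor diastereomer that can be removed.

**Alternative 2:** The cut is C3–C3a, with the hydroxymethyl carbon traced back to C4 of a flavanone. In the forward step PhI(OAc)2 and H2SO4 in trimethyl orthoformate would let the trivalent iodine reagent attack C3 of the enol ether of (2S)-2-[4-(benzyloxy)-3-methoxyphenyl]-8-methoxy-6-{3-[(triisopropylsilyl)oxy]propyl}-2,3-dihydro-4H-chromen-4-one A4. Methanol would add at C4, and the ring A carbon would migrate from C4 to C3 as iodobenzene leaves, so C4 leaves the ring as the ester carbon. The product would be methyl (2S,3S)-trans-2-[4-(benzyloxy)-3-methoxyphenyl]-7-methoxy-5-{3-[(triisopropylsilyl)oxy]propyl}-2,3-dihydro-1-benzofuran-3-carboxylate A5, which a hydride reduction would take to the hydroxymethyl compound.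
- In favour: the flavanone skeleton comes from a simple aldol-type condensation of two aromatic carbonyl partners, C2 is set before the rearrangement and is not a migrating centre, and the chain is in place without bromine.
- Against: ring B is 4-alkoxy-3-methoxy-substituted, which is the pattern that favours the competing shift of ring B from C2 to C3 and dehydrogenation across C2–C3. The strongly acidic medium threatens the silyl ether and can open the pyranone by retro-oxa-Michael reaction, which racemises C2. An enantioselective entry to a flavanone with so electron-rich a ring B is itself uncertain for the same reason. The ester enolate of A5 can expel the ring A phenoxide.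
- Comparison: the step count would be lower than in the chosen plan (about eleven), which is a point for Alternative 2. On the trans relation it is the equal, because C3 of A5 is epimerisable and one centre directs the other under thermodynamic control. On mechanism the migratory preference works against it for exactly this ring B, whereas in the chosen plan the electron-rich ring B drives the key step.

**Alternative 3:** The cut is C3–C3a together with the C–O bond of the primary hydroxyl. In the forward step Bu3SnH under air would abstract iodine from 1-{[(1S)-1-[4-(benzyloxy)-3-methoxyphenyl]prop-2-en-1-yl]oxy}-2-iodo-6-methoxy-4-{3-[(triisopropylsilyl)oxy]propyl}benzene A6. The aryl radical at the future C3a would add 5-exo-trig to the internal alkene carbon, and the exocyclic primary radical would be trapped by O2. Reduction of the hydroperoxide would give [(2S,3R)-2-[4-(benzyloxy)-3-methoxyphenyl]-7-methoxy-5-{3-[(triisopropylsilyl)oxy]propyl}-2,3-dihydro-1-benzofuran-3-yl]methanol A7.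
- In favour: C2 is set in A6 by an enantioselective allylic etherification, and the cyclisation gives the hydroxymethyl group already free and distinct from the silylated chain hydroxyl. On protecting-group economy and step count (about ten) Alternative 3 is the better.
- Against: the 2,3-relation is set in an irreversible radical addition. With one substituent at the ether carbon the trans preference is usually moderate and cannot be corrected by equilibration. The allylic, benzylic, oxygen-bearing C–H of A6 is open to hydrogen abstraction under aerobic radical conditions, and reduction without oxygen capture competes. Stoichiometric organotin under air is the least attractive option for safety and purification, and the end game again needs hydrogenolysis beside the sulfate.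
- Comparison: on structure the two plans are equal in fixing one centre first and letting it direct the other. On mechanism the chosen plan is better, because its ring closure is reversible and self-correcting towards trans. On safety the chosen plan avoids tin.

Key step: step 13

Assumption: 28 is taken as the free hydrogen sulfate exactly as drawn; the sodium salt 27 is the storage form, and the acid is liberated only in the last operation, cold.

## Route

Step 1
Reactants: 1 5-bromo-2-hydroxy-3-methoxybenzaldehyde
Product: 2 5-bromo-3-methoxy-2-(prop-2-en-1-yloxy)benzaldehyde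
Conditions: allyl bromide, K2CO3, DMF, rt
Reagents that add atoms: allyl bromide, C=CCBr
Why: Williamson ether synthesis on the acidic ortho-formyl phenol; the allyl ether survives ylide, enolate and hydride chemistry and is later removed without touching C–Br.

Step 2
Reactants: 2 5-bromo-3-methoxy-2-(prop-2-en-1-yloxy)benzaldehyde
Product: 3 5-bromo-1-methoxy-3-(2-methoxyethenyl)-2-(prop-2-en-1-yloxy)benzene (E/Z mixture)
Conditions: MeOCH2PPh3Cl, KOt-Bu, THF, 0 °C → rt
Reagents that add atoms: (methoxymethyl)triphenylphosphonium chloride, COC[P+](c1ccccc1)(c1ccccc1)c1ccccc1.[Cl-]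
Why: Wittig olefination with the methoxymethylene ylide adds the one carbon needed; the alkene geometry is irrelevant because both isomers hydrolyse to the same aldehyde.

Step 3
Reactants: 3 5-bromo-1-methoxy-3-(2-methoxyethenyl)-2-(prop-2-en-1-yloxy)benzene
Product: 4 [5-bromo-3-methoxy-2-(prop-2-en-1-yloxy)phenyl]acetaldehyde
Conditions: 2 M HCl, THF, 40 °C; used crude
Reagents that add atoms: water, O
Why: Acid-catalysed enol ether hydrolysis (C-protonation, hydration, loss of methanol) gives the arylacetaldehyde, which is carried on at once because it enolises easily.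

Step 4
Reactants: 4 [5-bromo-3-methoxy-2-(prop-2-en-1-yloxy)phenyl]acetaldehyde
Product: 5 [5-bromo-3-methoxy-2-(prop-2-en-1-yloxy)phenyl]acetic acid
Conditions: NaClO2, NaH2PO4, 2-methyl-2-butene, t-BuOH/H2O, 0 °C → rt
Reagents that add atoms: sodium chlorite, [Na+].[O-]Cl=O
Why: Pinnick oxidation converts the aldehyde to the acid under buffered conditions; the scavenger removes hypochlorous acid so the arene and the allyl ether are not chlorinated.

Step 5
Reactants: 5 [5-bromo-3-methoxy-2-(prop-2-en-1-yloxy)phenyl]acetic acid; 6 (4R)-4-benzyl-1,3-oxazolidin-2-one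
Product: 8 (4R)-4-benzyl-3-{[5-bromo-3-methoxy-2-(prop-2-en-1-yloxy)phenyl]acetyl}-1,3-oxazolidin-2-one, via mixed pivalic anhydride 7 (not isolated)
Conditions: t-BuCOCl, Et3N, THF, −20 °C; then 6, LiCl, −20 °C → rt
Reagents that add atoms: none
Why: N-acylation of the oxazolidinone through the mixed anhydride under LiCl/Et3N activation; attack occurs at the less hindered arylacetyl carbonyl and no stereocentre is created.

Step 6
Reactants: 9 vanillin (4-hydroxy-3-methoxybenzaldehyde)
Product: 10 3-methoxy-4-(prop-2-en-1-yloxy)benzaldehyde
Conditions: allyl bromide, K2CO3, DMF, rt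
Reagents that add atoms: allyl bromide, C=CCBr
Why: Williamson ether synthesis; the same protecting group as on ring A lets both phenols be released together later.

Step 7
Reactants: 10 3-methoxy-4-(prop-2-en-1-yloxy)benzaldehyde
Product: 11 [3-methoxy-4-(prop-2-en-1-yloxy)phenyl]methanol
Conditions: NaBH4, MeOH, 0 °C
Reagents that add atoms: none
Why: Borohydride reduction of an aromatic aldehyde to the benzylic alcohol; the allyl ether is inert.

Step 8
Reactants: 11 [3-methoxy-4-(prop-2-en-1-yloxy)phenyl]methanol
Product: 12 4-(bromomethyl)-2-methoxy-1-(prop-2-en-1-yloxy)benzene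
Conditions: PBr3, Et2O, 0 °C; used at once
Reagents that add atoms: phosphorus tribromide, BrP(Br)Br
Why: Substitution of the activated benzylic alcohol through its phosphite ester; the electron-rich bromide is labile, so it is used directly in the alkylation.

Step 9
Reactants: 8 (4R)-4-benzyl-3-{[5-bromo-3-methoxy-2-(prop-2-en-1-yloxy)phenyl]acetyl}-1,3-oxazolidin-2-one; 12 4-(bromomethyl)-2-methoxy-1-(prop-2-en-1-yloxy)benzene
Product: 14 (4R)-4-benzyl-3-{(2R)-2-[5-bromo-3-methoxy-2-(prop-2-en-1-yloxy)phenyl]-3-[3-methoxy-4-(prop-2-en-1-yloxy)phenyl]propanoyl}-1,3-oxazolidin-2-one, via sodium enolate 13 (not isolated)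
Conditions: NaN(SiMe3)2, THF, −78 °C; then 12, −78 → −30 °C; AcOH quench at −78 °C
Reagents that add atoms: none
Why: Oxazolidinone-auxiliary enolate alkylation, a known reaction for arylacetyl imides with benzylic bromides; the chelated (Z)-sodium enolate is shielded on one face by the C4 benzyl group, so the electrophile enters from the other face and the (4R) auxiliary should give the (2R) centre, with any minor diastereomer separable.

Step 10
Reactants: 14 (4R)-4-benzyl-3-{(2R)-2-[5-bromo-3-methoxy-2-(prop-2-en-1-yloxy)phenyl]-3-[3-methoxy-4-(prop-2-en-1-yloxy)phenyl]propanoyl}-1,3-oxazolidin-2-one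
Product: 15 (2R)-2-[5-bromo-3-methoxy-2-(prop-2-en-1-yloxy)phenyl]-3-[3-methoxy-4-(prop-2-en-1-yloxy)phenyl]propan-1-ol
Conditions: LiBH4, MeOH (1 equiv), THF, 0 °C
Reagents that add atoms: none
Why: Reductive cleavage of the N-acyl oxazolidinone at the exocyclic carbonyl gives the primary alcohol and returns the auxiliary; the stereocentre is not a reacting centre and the label stays (R).

Step 11
Reactants: 15 (2R)-2-[5-bromo-3-methoxy-2-(prop-2-en-1-yloxy)phenyl]-3-[3-methoxy-4-(prop-2-en-1-yloxy)phenyl]propan-1-ol
Product: 16 (2R)-2-[5-bromo-3-methoxy-2-(prop-2-en-1-yloxy)phenyl]-3-[3-methoxy-4-(prop-2-en-1-yloxy)phenyl]propyl acetate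
Conditions: Ac2O, pyridine, DMAP (cat.), CH2Cl2, 0 °C → rt
Reagents that add atoms: acetic anhydride, CC(=O)OC(C)=O
Why: Standard acylation of the only free hydroxyl, done before the phenols are released so that no selectivity question arises.

Step 12
Reactants: 16 (2R)-2-[5-bromo-3-methoxy-2-(prop-2-en-1-yloxy)phenyl]-3-[3-methoxy-4-(prop-2-en-1-yloxy)phenyl]propyl acetate
Product: 17 (2R)-2-(5-bromo-2-hydroxy-3-methoxyphenyl)-3-(4-hydroxy-3-methoxyphenyl)propyl acetate
Conditions: Pd(PPh3)4 (5 mol%), morpholine, THF, rt
Reagents that add atoms: none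
Why: Tsuji–Trost-type deallylation; zerovalent palladium ionises both aryl allyl ethers to allyl complexes that morpholine intercepts, while at room temperature the phosphine-ligated catalyst should not insert into the electron-rich C–Br bond and the acetate is untouched.

Step 13
Reactants: 17 (2R)-2-(5-bromo-2-hydroxy-3-methoxyphenyl)-3-(4-hydroxy-3-methoxyphenyl)propyl acetate
Product: 19 [(2S,3R)-5-bromo-2-(4-hydroxy-3-methoxyphenyl)-7-methoxy-2,3-dihydro-1-benzofuran-3-yl]methyl acetate, via para-quinone methide 18 (not isolated)
Conditions: Ag2O (1.2 equiv), CH2Cl2 (0.01 M), rt, dark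
Reagents that add atoms: none
Why: Ag2O removes two electrons and the benzylic proton from the 4-alkyl-2-methoxyphenol ring of 17 (phenoxyl radical, then loss of hydrogen from the CH2 para to oxygen) to give the para-quinone methide 18; the ring A hydroxyl then adds to its exocyclic carbon and ring B rearomatises. The closest known reaction type is the oxidation of 4-alkyl-2-methoxyphenols to para-quinone methides with intramolecular capture by a phenol, the ring-closing half of phenylcoumaran formation. The dihydrofuran closes in the 5-exo-trig mode: O1 attacks the methide carbon (future C2), whose C=C bond lies outside the new ring, in a 1,6-conjugate addition. The new centre C2 is set by substrate control from C3: the phenol oxygen should approach the methide face anti to the acetoxymethyl group, and because the addition is reversible through the phenoxide of 19 the more stable 2,3-trans ring should accumulate, giving (2S,3R). The step needs chemoselective oxidation of ring B; ring A is made less electron-rich by bromine, cannot form a para-quinone methide because C5 is occupied, and its only benzylic hydrogen (C3–H) lies near the ring plane between the ortho substituents, badly aligned for the ortho-quinone methide that would erase the stereocentre. Ag2O is chosen over DDQ because DDQ would be more likely to dehydrogenate 19 to the benzofuran; the oxidant is kept near one equivalent and the solution dilute, since 19 keeps an oxidisable phenol and ring B has a free ortho position open to radical coupling.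

Step 14
Reactants: 19 [(2S,3R)-5-bromo-2-(4-hydroxy-3-methoxyphenyl)-7-methoxy-2,3-dihydro-1-benzofuran-3-yl]methyl acetate
Product: 20 4-[(2S,3R)-3-(acetoxymethyl)-5-bromo-7-methoxy-2,3-dihydro-1-benzofuran-2-yl]-2-methoxyphenyl acetate
Conditions: Ac2O, pyridine, rt
Reagents that add atoms: acetic anhydride, CC(=O)OC(C)=O
Why: Phenol acylation masks the ring B hydroxyl against sulfation; it also removes the free para-hydroxyl that makes the C2–O1 bond labile.

Step 15
Reactants: 21 allyl alcohol (prop-2-en-1-ol)
Product: 22 tert-butyldimethyl(prop-2-en-1-yloxy)silane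
Conditions: TBSCl, imidazole, CH2Cl2, 0 °C → rt
Reagents that add atoms: tert-butyldimethylsilyl chloride, CC(C)(C)[Si](C)(C)Cl
Why: Standard silylation of a primary alcohol; the silyl ether is orthogonal to the acetates carried by the coupling partner.

Step 16
Reactants: 22 tert-butyldimethyl(prop-2-en-1-yloxy)silane; 20 4-[(2S,3R)-3-(acetoxymethyl)-5-bromo-7-methoxy-2,3-dihydro-1-benzofuran-2-yl]-2-methoxyphenyl acetate
Product: 24 4-[(2S,3R)-3-(acetoxymethyl)-5-{3-[(tert-butyldimethylsilyl)oxy]propyl}-7-methoxy-2,3-dihydro-1-benzofuran-2-yl]-2-methoxyphenyl acetate, via alkylborane 23 (not isolated)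
Conditions: 22, 9-BBN-H, THF, 0 °C → rt; then 20, Pd(OAc)2 (3 mol%), SPhos (6 mol%), K3PO4·H2O, THF, 40 °C
Reagents that add atoms: none
Why: Anti-Markovnikov hydroboration of the terminal alkene followed by B-alkyl Suzuki–Miyaura coupling; the electron-rich biarylphosphine lets palladium insert into the electron-rich C5–Br bond at mild temperature, and the hydrated phosphate activates the borane with little free hydroxide, to spare the acetates.

Step 17
Reactants: 24 4-[(2S,3R)-3-(acetoxymethyl)-5-{3-[(tert-butyldimethylsilyl)oxy]propyl}-7-methoxy-2,3-dihydro-1-benzofuran-2-yl]-2-methoxyphenyl acetate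
Product: 25 4-[(2S,3R)-3-(acetoxymethyl)-5-(3-hydroxypropyl)-7-methoxy-2,3-dihydro-1-benzofuran-2-yl]-2-methoxyphenyl acetate
Conditions: HF·pyridine, pyridine, THF, 0 °C → rt
Reagents that add atoms: none
Why: Fluoride-driven cleavage of the primary silyl ether under buffered, non-basic conditions that leave the aryl and alkyl acetates in place.

Step 18
Reactants: 25 4-[(2S,3R)-3-(acetoxymethyl)-5-(3-hydroxypropyl)-7-methoxy-2,3-dihydro-1-benzofuran-2-yl]-2-methoxyphenyl acetate
Product: 26 sodium 3-[(2S,3R)-3-(acetoxymethyl)-2-(4-acetoxy-3-methoxyphenyl)-7-methoxy-2,3-dihydro-1-benzofuran-5-yl]propyl sulfate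
Conditions: SO3·pyridine (3 equiv), DMF, rt; then aq NaHCO3
Reagents that add atoms: sulfur trioxide–pyridine complex, O=S(=O)([O-])[n+]1ccccc1; sodium hydrogen carbonate, [Na+].OC([O-])=O
Why: O-sulfation of the only free hydroxyl by the sulfur trioxide–amine complex; the hydrogen carbonate work-up gives the sodium salt, which can be handled without acid.

Step 19
Reactants: 26 sodium 3-[(2S,3R)-3-(acetoxymethyl)-2-(4-acetoxy-3-methoxyphenyl)-7-methoxy-2,3-dihydro-1-benzofuran-5-yl]propyl sulfate
Product: 28 3-[(2S,3R)-2-(4-hydroxy-3-methoxyphenyl)-3-(hydroxymethyl)-7-methoxy-2,3-dihydro-1-benzofuran-5-yl]propyl hydrogen sulfate, via sodium salt 27 (not isolated)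
Conditions: NaOMe (2 equiv), MeOH, 0 °C → rt; then 1 M HCl at 0 °C to pH 7 and on to pH 2; C18 desalting (dilute HCl wash), lyophilisation
Reagents that add atoms: none
Why: Zemplén-type transesterification removes both acetates while the sulfate monoester anion is inert to methoxide; cold acidification then gives the hydrogen sulfate, and neither C2 nor C3 is a reacting centre.

## Compound list

1 | 5-bromo-2-hydroxy-3-methoxybenzaldehyde | COc1cc(Br)cc(C=O)c1O | starting material
2 | 5-bromo-3-methoxy-2-(prop-2-en-1-yloxy)benzaldehyde | C=CCOc1c(OC)cc(Br)cc1C=O | intermediate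
3 | 5-bromo-1-methoxy-3-(2-methoxyethenyl)-2-(prop-2-en-1-yloxy)benzene (E/Z mixture) | C=CCOc1c(OC)cc(Br)cc1C=COC | intermediate
4 | [5-bromo-3-methoxy-2-(prop-2-en-1-yloxy)phenyl]acetaldehyde | C=CCOc1c(OC)cc(Br)cc1CC=O | intermediate
5 | [5-bromo-3-methoxy-2-(prop-2-en-1-yloxy)phenyl]acetic acid | C=CCOc1c(OC)cc(Br)cc1CC(=O)O | intermediate
6 | (4R)-4-benzyl-1,3-oxazolidin-2-one | O=C1N[C@H](Cc2ccccc2)CO1 | starting material
7 | [5-bromo-3-methoxy-2-(prop-2-en-1-yloxy)phenyl]acetic pivalic anhydride (not isolated) | C=CCOc1c(OC)cc(Br)cc1CC(=O)OC(=O)C(C)(C)C | intermediate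
8 | (4R)-4-benzyl-3-{[5-bromo-3-methoxy-2-(prop-2-en-1-yloxy)phenyl]acetyl}-1,3-oxazolidin-2-one | C=CCOc1c(OC)cc(Br)cc1CC(=O)N1C(=O)OC[C@H]1Cc1ccccc1 | intermediate
9 | vanillin (4-hydroxy-3-methoxybenzaldehyde) | COc1cc(C=O)ccc1O | starting material
10 | 3-methoxy-4-(prop-2-en-1-yloxy)benzaldehyde | C=CCOc1ccc(C=O)cc1OC | intermediate
11 | [3-methoxy-4-(prop-2-en-1-yloxy)phenyl]methanol | C=CCOc1ccc(CO)cc1OC | intermediate
12 | 4-(bromomethyl)-2-methoxy-1-(prop-2-en-1-yloxy)benzene | C=CCOc1ccc(CBr)cc1OC | intermediate
13 | sodium (Z)-enolate of 8 (not isolated) | C=CCOc1c(OC)cc(Br)cc1/C=C(\[O-])N1C(=O)OC[C@H]1Cc1ccccc1.[Na+] | intermediate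
14 | (4R)-4-benzyl-3-{(2R)-2-[5-bromo-3-methoxy-2-(prop-2-en-1-yloxy)phenyl]-3-[3-methoxy-4-(prop-2-en-1-yloxy)phenyl]propanoyl}-1,3-oxazolidin-2-one | C=CCOc1ccc(C[C@@H](C(=O)N2C(=O)OC[C@H]2Cc2ccccc2)c2cc(Br)cc(OC)c2OCC=C)cc1OC | intermediate
15 | (2R)-2-[5-bromo-3-methoxy-2-(prop-2-en-1-yloxy)phenyl]-3-[3-methoxy-4-(prop-2-en-1-yloxy)phenyl]propan-1-ol | C=CCOc1ccc(C[C@@H](CO)c2cc(Br)cc(OC)c2OCC=C)cc1OC | intermediate
16 | (2R)-2-[5-bromo-3-methoxy-2-(prop-2-en-1-yloxy)phenyl]-3-[3-methoxy-4-(prop-2-en-1-yloxy)phenyl]propyl acetate | C=CCOc1ccc(C[C@@H](COC(C)=O)c2cc(Br)cc(OC)c2OCC=C)cc1OC | intermediate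
17 | (2R)-2-(5-bromo-2-hydroxy-3-methoxyphenyl)-3-(4-hydroxy-3-methoxyphenyl)propyl acetate | COc1cc(C[C@@H](COC(C)=O)c2cc(Br)cc(OC)c2O)ccc1O | intermediate
18 | 4-[(2R)-3-acetoxy-2-(5-bromo-2-hydroxy-3-methoxyphenyl)propylidene]-2-methoxycyclohexa-2,5-dien-1-one (not isolated) | COC1=CC(=C[C@@H](COC(C)=O)c2cc(Br)cc(OC)c2O)C=CC1=O | intermediate
19 | [(2S,3R)-5-bromo-2-(4-hydroxy-3-methoxyphenyl)-7-methoxy-2,3-dihydro-1-benzofuran-3-yl]methyl acetate | COc1cc([C@H]2Oc3c(OC)cc(Br)cc3[C@@H]2COC(C)=O)ccc1O | intermediate
20 | 4-[(2S,3R)-3-(acetoxymethyl)-5-bromo-7-methoxy-2,3-dihydro-1-benzofuran-2-yl]-2-methoxyphenyl acetate | COc1cc([C@H]2Oc3c(OC)cc(Br)cc3[C@@H]2COC(C)=O)ccc1OC(C)=O | intermediate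
21 | allyl alcohol (prop-2-en-1-ol) | C=CCO | starting material
22 | tert-butyldimethyl(prop-2-en-1-yloxy)silane | C=CCO[Si](C)(C)C(C)(C)C | intermediate
23 | 9-{3-[(tert-butyldimethylsilyl)oxy]propyl}-9-borabicyclo[3.3.1]nonane (not isolated) | CC(C)(C)[Si](C)(C)OCCCB1C2CCCC1CCC2 | intermediate
24 | 4-[(2S,3R)-3-(acetoxymethyl)-5-{3-[(tert-butyldimethylsilyl)oxy]propyl}-7-methoxy-2,3-dihydro-1-benzofuran-2-yl]-2-methoxyphenyl acetate | COc1cc([C@H]2Oc3c(OC)cc(CCCO[Si](C)(C)C(C)(C)C)cc3[C@@H]2COC(C)=O)ccc1OC(C)=O | intermediate
25 | 4-[(2S,3R)-3-(acetoxymethyl)-5-(3-hydroxypropyl)-7-methoxy-2,3-dihydro-1-benzofuran-2-yl]-2-methoxyphenyl acetate | COc1cc([C@H]2Oc3c(OC)cc(CCCO)cc3[C@@H]2COC(C)=O)ccc1OC(C)=O | intermediate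
26 | sodium 3-[(2S,3R)-3-(acetoxymethyl)-2-(4-acetoxy-3-methoxyphenyl)-7-methoxy-2,3-dihydro-1-benzofuran-5-yl]propyl sulfate | COc1cc([C@H]2Oc3c(OC)cc(CCCOS(=O)(=O)[O-])cc3[C@@H]2COC(C)=O)ccc1OC(C)=O.[Na+] | intermediate
27 | sodium 3-[(2S,3R)-2-(4-hydroxy-3-methoxyphenyl)-3-(hydroxymethyl)-7-methoxy-2,3-dihydro-1-benzofuran-5-yl]propyl sulfate (not isolated) | COc1cc([C@H]2Oc3c(OC)cc(CCCOS(=O)(=O)[O-])cc3[C@@H]2CO)ccc1O.[Na+] | intermediate
28 | 3-[(2S,3R)-2-(4-hydroxy-3-methoxyphenyl)-3-(hydroxymethyl)-7-methoxy-2,3-dihydro-1-benzofuran-5-yl]propyl hydrogen sulfate | COc1cc([C@H]2Oc3c(OC)cc(CCCOS(=O)(=O)O)cc3[C@@H]2CO)ccc1O | target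

## Step count and least certain steps

Total step count: 19. Longest linear sequence: 15 steps (steps 1–5, 9–14 and 16–19); steps 6–8 and step 15 are side branches.

**Step 13 (key step).** The oxidation may not stay on ring B. A ring A phenoxyl radical could lose the C3 hydrogen and erase the stereocentre. Ring B phenoxyl radicals could couple through the free ortho position. The quinone methide could tautomerise to a stilbene by loss of the C3 hydrogen before O1 adds. The product could be oxidised a second time and aromatise.

The fallback makes the same O1–C2 bond without an oxidant, from a benzylic alcohol. It sets out from 5 and returns at 20.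
- Acid 5 is activated as 7 and acylates the antipodal auxiliary (4S)-4-benzyl-1,3-oxazolidin-2-one to give (4S)-4-benzyl-3-{[5-bromo-3-methoxy-2-(prop-2-en-1-yloxy)phenyl]acetyl}-1,3-oxazolidin-2-one F1.
- The dibutylboron enolate of F1 (Bu2BOTf, i-Pr2NEt, CH2Cl2, −78 °C) adds to aldehyde 10 in a syn-selective aldol reaction to give (4S)-4-benzyl-3-{(2S,3S)-2-[5-bromo-3-methoxy-2-(prop-2-en-1-yloxy)phenyl]-3-hydroxy-3-[3-methoxy-4-(prop-2-en-1-yloxy)phenyl]propanoyl}-1,3-oxazolidin-2-one F2. The boron aldol reaction uses the enolate face opposite to that of the sodium enolate alkylation, which is why the auxiliary antipode changes.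
- LiBH4 gives (1S,2R)-2-[5-bromo-3-methoxy-2-(prop-2-en-1-yloxy)phenyl]-1-[3-methoxy-4-(prop-2-en-1-yloxy)phenyl]propane-1,3-diol F3.
- Pd(PPh3)4 and morpholine free both phenols to give (1S,2R)-2-(5-bromo-2-hydroxy-3-methoxyphenyl)-1-(4-hydroxy-3-methoxyphenyl)propane-1,3-diol F4.
- Catalytic p-TsOH in CH2Cl2 ionises the 4-hydroxybenzylic alcohol, and the ring A phenol closes the trans ring to give 4-[(2S,3R)-5-bromo-3-(hydroxymethyl)-7-methoxy-2,3-dihydro-1-benzofuran-2-yl]-2-methoxyphenol F5.
- Ac2O in pyridine acetylates both hydroxyls and rejoins the route at 20.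

**Step 16.** The phosphate base may hydrolyse the phenolic acetate, and slow oxidative addition into the electron-rich C–Br bond may let protodeboronation or β-hydride elimination of the alkylborane take over. The fallback is a base-free Negishi coupling from 20 to 24. Commercial (3-bromopropoxy)(tert-butyl)dimethylsilane is converted with Zn and LiCl in THF into {3-[(tert-butyldimethylsilyl)oxy]propyl}zinc bromide F6, which is coupled with 20 using Pd(OAc)2 and SPhos in THF to give 24.

**Step 3.** The electron-rich arylacetaldehyde may enolise, self-condense or air-oxidise during hydrolysis and handling. The fallback avoids the aldehyde by a reductive Jocic homologation from 2 to 5. Sodium trichloroacetate and trichloroacetic acid in DMF convert 2 into racemic 1-[5-bromo-3-methoxy-2-(prop-2-en-1-yloxy)phenyl]-2,2,2-trichloroethan-1-ol F7. NaBH4 and NaOH in t-BuOH at 55 °C then open the derived dichloroepoxide with hydride at the benzylic carbon and hydrolyse the acyl chloride to 5.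

**Step 10.** Hydride may attack the ring carbonyl of the hindered imide and open the auxiliary, and the basic medium may epimerise the acidic α-aryl centre. The fallback separates cleavage from reduction, from 14 to 15. LiOH and H2O2 in THF/H2O at 0 °C hydrolyse the exocyclic acyl group to (2R)-2-[5-bromo-3-methoxy-2-(prop-2-en-1-yloxy)phenyl]-3-[3-methoxy-4-(prop-2-en-1-yloxy)phenyl]propanoic acid F8, and LiAlH4 in THF at 0 °C reduces F8 to 15.

## Further compounds

F1 | step 13 | (4S)-4-benzyl-3-{[5-bromo-3-methoxy-2-(prop-2-en-1-yloxy)phenyl]acetyl}-1,3-oxazolidin-2-one | C=CCOc1c(OC)cc(Br)cc1CC(=O)N1C(=O)OC[C@@H]1Cc1ccccc1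
F2 | step 13 | (4S)-4-benzyl-3-{(2S,3S)-2-[5-bromo-3-methoxy-2-(prop-2-en-1-yloxy)phenyl]-3-hydroxy-3-[3-methoxy-4-(prop-2-en-1-yloxy)phenyl]propanoyl}-1,3-oxazolidin-2-one | C=CCOc1ccc([C@@H](O)[C@@H](C(=O)N2C(=O)OC[C@@H]2Cc2ccccc2)c2cc(Br)cc(OC)c2OCC=C)cc1OC
F3 | step 13 | (1S,2R)-2-[5-bromo-3-methoxy-2-(prop-2-en-1-yloxy)phenyl]-1-[3-methoxy-4-(prop-2-en-1-yloxy)phenyl]propane-1,3-diol | C=CCOc1ccc([C@@H](O)[C@@H](CO)c2cc(Br)cc(OC)c2OCC=C)cc1OC
F4 | step 13 | (1S,2R)-2-(5-bromo-2-hydroxy-3-methoxyphenyl)-1-(4-hydroxy-3-methoxyphenyl)propane-1,3-diol | COc1cc([C@@H](O)[C@@H](CO)c2cc(Br)cc(OC)c2O)ccc1O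
F5 | step 13 | 4-[(2S,3R)-5-bromo-3-(hydroxymethyl)-7-methoxy-2,3-dihydro-1-benzofuran-2-yl]-2-methoxyphenol | COc1cc([C@H]2Oc3c(OC)cc(Br)cc3[C@@H]2CO)ccc1O
F6 | step 16 | {3-[(tert-butyldimethylsilyl)oxy]propyl}zinc bromide | CC(C)(C)[Si](C)(C)OCCC[Zn]Br
F7 | step 3 | 1-[5-bromo-3-methoxy-2-(prop-2-en-1-yloxy)phenyl]-2,2,2-trichloroethan-1-ol (racemic) | C=CCOc1c(OC)cc(Br)cc1C(O)C(Cl)(Cl)Cl
F8 | step 10 | (2R)-2-[5-bromo-3-methoxy-2-(prop-2-en-1-yloxy)phenyl]-3-[3-methoxy-4-(prop-2-en-1-yloxy)phenyl]propanoic acid | C=CCOc1ccc(C[C@@H](C(=O)O)c2cc(Br)cc(OC)c2OCC=C)cc1OC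
A1 | alternative 1 | 2-[2-(benzyloxy)-1-(4-methylbenzenesulfonyl)ethyl]-6-methoxy-4-{3-[(triisopropylsilyl)oxy]propyl}phenol (racemic) | COc1cc(CCCO[Si](C(C)C)(C(C)C)C(C)C)cc(C(COCc2ccccc2)S(=O)(=O)c2ccc(C)cc2)c1O
A2 | alternative 1 | trans-1-{[4-(benzyloxy)-3-methoxyphenyl]methyl}-2,5-dimethylthiolan-1-ium trifluoromethanesulfonate (one enantiomer; configuration not encoded in the SMILES) | COc1cc(C[S+]2C(C)CCC2C)ccc1OCc1ccccc1.[O-]S(=O)(=O)C(F)(F)F
A3 | alternative 1 | (2S,3R)-3-[(benzyloxy)methyl]-2-[4-(benzyloxy)-3-methoxyphenyl]-7-methoxy-5-{3-[(triisopropylsilyl)oxy]propyl}-2,3-dihydro-1-benzofuran | COc1cc([C@H]2Oc3c(OC)cc(CCCO[Si](C(C)C)(C(C)C)C(C)C)cc3[C@@H]2COCc2ccccc2)ccc1OCc1ccccc1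
A4 | alternative 2 | (2S)-2-[4-(benzyloxy)-3-methoxyphenyl]-8-methoxy-6-{3-[(triisopropylsilyl)oxy]propyl}-2,3-dihydro-4H-chromen-4-one | COc1cc([C@@H]2CC(=O)c3cc(CCCO[Si](C(C)C)(C(C)C)C(C)C)cc(OC)c3O2)ccc1OCc1ccccc1
A5 | alternative 2 | methyl (2S,3S)-trans-2-[4-(benzyloxy)-3-methoxyphenyl]-7-methoxy-5-{3-[(triisopropylsilyl)oxy]propyl}-2,3-dihydro-1-benzofuran-3-carboxylate | COc1cc([C@H]2Oc3c(OC)cc(CCCO[Si](C(C)C)(C(C)C)C(C)C)cc3[C@@H]2C(=O)OC)ccc1OCc1ccccc1
A6 | alternative 3 | 1-{[(1S)-1-[4-(benzyloxy)-3-methoxyphenyl]prop-2-en-1-yl]oxy}-2-iodo-6-methoxy-4-{3-[(triisopropylsilyl)oxy]propyl}benzene | C=C[C@H](Oc1c(I)cc(CCCO[Si](C(C)C)(C(C)C)C(C)C)cc1OC)c1ccc(OCc2ccccc2)c(OC)c1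
A7 | alternative 3 | [(2S,3R)-2-[4-(benzyloxy)-3-methoxyphenyl]-7-methoxy-5-{3-[(triisopropylsilyl)oxy]propyl}-2,3-dihydro-1-benzofuran-3-yl]methanol | COc1cc([C@H]2Oc3c(OC)cc(CCCO[Si](C(C)C)(C(C)C)C(C)C)cc3[C@@H]2CO)ccc1OCc1ccccc1
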